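**Assumption (one line):** atoms carry rifamycin-type locants (C15 amide carbonyl, C16–C29 ansa chain, C12 the methyl-bearing alkene carbon, C11 the aryl ketone carbon, C1–C8 the naphthoquinone, C5–C8 the four carbons of the new benzenoid ring); C11 and C7 of open-chain intermediates are carried as epimer mixtures because both centres are erased later (C7 in step 25, C11 in step 26).

## Retrosynthetic overview

1. Target ⇐ removal of the TBS ether and acetonide and oxidation of the C11 carbinol of macrocyclic naphthoquinone 44.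
2. 44 ⇐ seco amidobenzoquinone 41 by one-pot bis(silyloxy)diene formation and intramolecular Diels–Alder benzannulation; the benzenoid ring and the 23-membered ansa ring form in the same operation.
3. 41 ⇐ phenol oxidation (this makes the quinone ring, from 3-amino-2-methylphenol), Lindlar reduction and Sonogashira coupling of alkyne 31 with iodoacrylanilide 38; 31 ⇐ dianion aldol of methyl 2-methylacetoacetate with Z-enal 28.
4. 28 ⇐ Fráter–Seebach aldol (C23–C24) of β-hydroxy ester 24 with alkyne aldehyde 8.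
5. 8 ⇐ Roche ester plus Marshall propargylation; 24 ⇐ Crimmins aldol, Claisen, anti reduction, ozonolysis and chelation-controlled alkenyl addition. Ring order: quinone ring first (step 24), then benzenoid ring and macrocycle together (step 25).

## Route

Step 1
Reactants: 1 methyl (S)-3-hydroxy-2-methylpropanoate
Product: 2 methyl (S)-2-methyl-3-(triethylsilyloxy)propanoate
Conditions: TESCl, imidazole, CH2Cl2, 0 → 23 °C
Reagents that add atoms: chlorotriethylsilane, CC[Si](Cl)(CC)CC
Why: Imidazole-promoted silyl ether formation on the primary alcohol; the C22 stereocentre is not touched.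

Step 2
Reactants: 2 methyl (S)-2-methyl-3-(triethylsilyloxy)propanoate
Product: 3 (S)-2-methyl-3-(triethylsilyloxy)propanal
Conditions: i-Bu2AlH (1.05 equiv), CH2Cl2, −78 °C; aq. potassium sodium tartrate
Reagents that add atoms: none
Why: Partial ester reduction at −78 °C stops at the aldehyde oxidation level and does not epimerise the α-centre.

Step 3
Reactants: 4 (S)-but-3-yn-2-ol
Product: 5 (S)-but-3-yn-2-yl methanesulfonate
Conditions: MsCl, Et3N, CH2Cl2, −78 → 0 °C
Reagents that add atoms: methanesulfonyl chloride, CS(=O)(=O)Cl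
Why: O-sulfonylation with retention at carbon gives the propargylic mesylate for the Marshall reaction.

Step 4
Reactants: 3 (S)-2-methyl-3-(triethylsilyloxy)propanal; 5 (S)-but-3-yn-2-yl methanesulfonate
Product: 6 (2S,3R,4R)-2,4-dimethyl-1-(triethylsilyloxy)hex-5-yn-3-ol
Conditions: Pd(OAc)2 (5 mol %), PPh3 (5 mol %), InI (1.4 equiv), THF/HMPA 3:1, 0 → 23 °C
Reagents that add atoms: none
Why: Marshall propargylation: zerovalent palladium opens the mesylate by anti SN2′, InI transmetalates to a chiral allenylindium, and its cyclic SE2′ addition sets C20/C21 anti and overrides the Felkin bias of 3 to give the anti,anti triad (reagent control, dr about 8:1 expected).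

Step 5
Reactants: 6 (2S,3R,4R)-2,4-dimethyl-1-(triethylsilyloxy)hex-5-yn-3-ol
Product: 7 (2S,3R,4R)-3-(tert-butyldimethylsilyloxy)-2,4-dimethyl-1-(triethylsilyloxy)hex-5-yne
Conditions: TBSOTf, 2,6-lutidine, CH2Cl2, −78 → 0 °C
Reagents that add atoms: tert-butyldimethylsilyl trifluoromethanesulfonate, CC(C)(C)[Si](C)(C)OS(=O)(=O)C(F)(F)F
Why: Silyl triflate silylation of the hindered C21 alcohol; the primary TES ether survives.

Step 6
Reactants: 7 (2S,3R,4R)-3-(tert-butyldimethylsilyloxy)-2,4-dimethyl-1-(triethylsilyloxy)hex-5-yne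
Product: 8 (2R,3R,4R)-3-(tert-butyldimethylsilyloxy)-2,4-dimethylhex-5-ynal
Conditions: (COCl)2, DMSO, CH2Cl2, −78 → −35 °C; then Et3N, −78 → 0 °C
Reagents that add atoms: none
Why: Direct Swern oxidation of a primary TES ether (oxidative desilylation) gives the aldehyde in one step while the secondary TBS ether is inert; C22 is kept at low temperature.

Step 7
Reactants: 9 (R)-4-benzyl-3-propanoylthiazolidine-2-thione; 10 methacrolein
Product: 12 (R)-4-benzyl-3-[(2R,3R)-3-hydroxy-2,4-dimethylpent-4-enoyl]thiazolidine-2-thione, via chlorotitanium Z-enolate 11 (not isolated)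
Conditions: TiCl4 (1.05 equiv), i-Pr2NEt (1.1 equiv), NMP (1.1 equiv), CH2Cl2, 0 °C; then 10, 0 °C
Reagents that add atoms: none
Why: Crimmins titanium aldol under the non-chelated (Evans syn) regime: the Z-enolate and the auxiliary face set C26 and C27 syn with the required absolute sense.

Step 8
Reactants: 12 (R)-4-benzyl-3-[(2R,3R)-3-hydroxy-2,4-dimethylpent-4-enoyl]thiazolidine-2-thione; 13 potassium methyl malonate
Product: 14 methyl (4R,5R)-5-hydroxy-4,6-dimethyl-3-oxohept-6-enoate
Conditions: MgCl2, imidazole, THF, 23 °C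
Reagents that add atoms: none
Why: Masamune-type decarboxylative Claisen condensation: the magnesium malonate is acylated by the activated N-acylthiazolidinethione and loses CO2, releasing the auxiliary without touching C26/C27.

Step 9
Reactants: 14 methyl (4R,5R)-5-hydroxy-4,6-dimethyl-3-oxohept-6-enoate
Product: 15 methyl (3S,4S,5R)-3,5-dihydroxy-4,6-dimethylhept-6-enoate
Conditions: Me4NBH(OAc)3, MeCN/AcOH 1:1, −30 °C
Reagents that add atoms: none
Why: Evans–Saksena reduction: hydride is delivered intramolecularly from the C27 alkoxyborohydride, setting C25 1,3-anti to C27 (and therefore anti to the C26 methyl).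

Step 10
Reactants: 15 methyl (3S,4S,5R)-3,5-dihydroxy-4,6-dimethylhept-6-enoate
Product: 16 methyl (3S,4S,5R)-3,5-dihydroxy-4-methyl-6-oxoheptanoate
Conditions: O3, CH2Cl2/MeOH 4:1, −78 °C; then Me2S, −78 → 23 °C
Reagents that add atoms: ozone, [O-][O+]=O
Why: Ozonolysis of the 1,1-disubstituted alkene unveils the C28 methyl ketone; used crude because the α-hydroxy ketone is sensitive.

Step 11
Reactants: 17 prop-2-yn-1-ol
Product: 19 (Z)-3-iodo-2-methylprop-2-en-1-ol, via alkenylmagnesium alkoxide 18 (not isolated)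
Conditions: MeMgBr (2.5 equiv), CuI (10 mol %), THF, −10 → 23 °C; then I2, −78 → 0 °C
Reagents that add atoms: methylmagnesium bromide, C[Mg]Br; iodine, II
Why: Duboudin copper-catalysed anti carbomagnesiation of the propargylic alkoxide gives a chelated alkenylmagnesium whose iodinolysis fixes the Z geometry (iodine cis to CH2OH), the future C29=C12 geometry.

Step 12
Reactants: 19 (Z)-3-iodo-2-methylprop-2-en-1-ol
Product: 20 (Z)-tert-butyl[(3-iodo-2-methylprop-2-en-1-yl)oxy]dimethylsilane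
Conditions: TBSCl, imidazole, CH2Cl2, 0 → 23 °C
Reagents that add atoms: tert-butyl(chloro)dimethylsilane, CC(C)(C)[Si](C)(C)Cl
Why: Silyl ether formation protects the C11 hydroxyl for the organometallic chemistry.

Step 13
Reactants: 16 methyl (3S,4S,5R)-3,5-dihydroxy-4-methyl-6-oxoheptanoate; 20 (Z)-tert-butyl[(3-iodo-2-methylprop-2-en-1-yl)oxy]dimethylsilane
Product: 23 methyl (3S,4S,5R,6R,7Z)-9-(tert-butyldimethylsilyloxy)-3,5,6-trihydroxy-4,6,8-trimethylnon-7-enoate, via alkenyllithium 21 (not isolated), via alkenylmagnesium bromide 22 (not isolated)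
Conditions: 20 (4 equiv), t-BuLi (8 equiv), Et2O, −78 °C; MgBr2·OEt2 (4.2 equiv), −78 → −40 °C; then 16, CH2Cl2, −78 → −40 °C
Reagents that add atoms: none
Why: Iodine–lithium exchange with retention, transmetalation to magnesium, then Cram-chelate addition: two equivalents deprotonate the hydroxyls, the C27 alkoxide and C28 carbonyl chelate magnesium, and the alkenyl group adds anti to the C26 branch to give the 27,28-syn diol (28R); the ketone reacts far faster than the ester at −78 °C.

Step 14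
Reactants: 23 methyl (3S,4S,5R,6R,7Z)-9-(tert-butyldimethylsilyloxy)-3,5,6-trihydroxy-4,6,8-trimethylnon-7-enoate
Product: 24 methyl (3S,4S)-3-hydroxy-4-{(4R,5R)-5-[(Z)-3-(tert-butyldimethylsilyloxy)-2-methylprop-1-en-1-yl]-2,2,5-trimethyl-1,3-dioxolan-4-yl}pentanoate
Conditions: Me2C(OMe)2, PPTS (cat.), CH2Cl2, 23 °C
Reagents that add atoms: 2,2-dimethoxypropane, COC(C)(C)OC
Why: Thermodynamic acetonide formation prefers the trans-dioxolane of the syn-1,2-diol over the twist-boat dioxane of the anti-1,3-diol, leaving only the C25 hydroxyl free.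

Step 15
Reactants: 24 methyl (3S,4S)-3-hydroxy-4-{(4R,5R)-5-[(Z)-3-(tert-butyldimethylsilyloxy)-2-methylprop-1-en-1-yl]-2,2,5-trimethyl-1,3-dioxolan-4-yl}pentanoate; 8 (2R,3R,4R)-3-(tert-butyldimethylsilyloxy)-2,4-dimethylhex-5-ynal
Product: 26 open-chain C18–C11 aldol adduct (C24 methyl ester; 23,25-diol; 21-OTBS; 27,28-acetonide; C11H2OTBS; C18≡C19 alkyne; 12Z), via dilithium dianion 25 (not isolated)
Conditions: LiN(i-Pr)2 (2.2 equiv), THF, −78 → −20 °C; then 8, −78 °C; aq. NH4Cl
Reagents that add atoms: none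
Why: Fráter–Seebach aldol: the lithium-chelated Z(O)-enolate dianion reacts anti to the C26 branch of the C25 alkoxide (sets C24), the closed transition state gives the 23,24-syn aldol, and a Z-enolate prefers the anti-Felkin face of the α-methyl aldehyde (C23 anti to the C22 methyl), so all three preferences converge on 26.

Step 16
Reactants: 26 open-chain C18–C11 aldol adduct
Product: 27 C11 allylic alcohol (as 26 but C11H2OH)
Conditions: HF·pyridine, pyridine, THF, 0 °C
Reagents that add atoms: none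
Why: Buffered fluoride desilylation removes the primary allylic TBS ether much faster than the hindered secondary C21 TBS ether; the acetonide is stable.

Step 17
Reactants: 27 C11 allylic alcohol
Product: 28 (Z)-enal (as 27 but C11HO)
Conditions: activated MnO2 (20 equiv), CH2Cl2, 23 °C
Reagents that add atoms: none
Why: MnO2 oxidises only the allylic alcohol (the C23 and C25 alcohols are untouched) and keeps the Z geometry; the acetonide at O28 prevents lactol formation.

Step 18
Reactants: 28 (Z)-enal; 29 methyl 2-methyl-3-oxobutanoate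
Product: 31 δ-hydroxy β-keto ester (28 extended by C5–C8: C11H(OH)–C5H2–C6(=O)–C7H(Me)–C8O2Me; C11 and C7 epimers), via sodium lithium dianion 30 (not isolated)
Conditions: 29 (6 equiv), NaH, THF, 0 °C; n-BuLi, 0 °C; then 28, −78 °C; aq. NH4Cl
Reagents that add atoms: none
Why: Weiler dianion aldol: the γ-carbanion adds 1,2 to the enal; excess dianion absorbs the hydroxyl and alkyne protons, and the new C11 centre is irrelevant because it is oxidised in step 26.

Step 19
Reactants: 32 diethyl 2-methylmalonate; 33 iodoform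
Product: 34 diethyl 2-(diiodomethyl)-2-methylmalonate
Conditions: NaH, Et2O, reflux
Reagents that add atoms: none
Why: C-alkylation of the sodium malonate with iodoform (carbenoid pathway) installs the CHI2 group.

Step 20
Reactants: 34 diethyl 2-(diiodomethyl)-2-methylmalonate
Product: 35 (E)-3-iodo-2-methylprop-2-enoic acid
Conditions: KOH, EtOH/H2O 3:1, reflux; then aq. HCl
Reagents that add atoms: potassium hydroxide, [K+].[OH-]
Why: Saponification followed by decarboxylative (Grob-type) elimination of iodide gives the E-configured iodoacrylic acid.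

Step 21
Reactants: 35 (E)-3-iodo-2-methylprop-2-enoic acid; 36 3-amino-2-methylphenol
Product: 38 (E)-N-(3-hydroxy-2-methylphenyl)-3-iodo-2-methylprop-2-enamide, via acid chloride 37 (not isolated)
Conditions: (COCl)2, DMF (cat.), CH2Cl2, 0 → 23 °C; then 36, NaHCO3, THF/H2O, 0 °C
Reagents that add atoms: none
Why: Schotten–Baumann acylation: the aniline nitrogen is far more nucleophilic than the neutral phenol, so the amide forms selectively and the alkene geometry is retained.

Step 22
Reactants: 31 δ-hydroxy β-keto ester; 38 (E)-N-(3-hydroxy-2-methylphenyl)-3-iodo-2-methylprop-2-enamide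
Product: 39 enyne anilide (C18 of 31 joined to C17 of the (E)-2-methylacrylanilide; phenol free)
Conditions: Pd(PPh3)2Cl2 (5 mol %), CuI (10 mol %), Et3N, THF, 23 °C
Reagents that add atoms: none
Why: Sonogashira coupling of the terminal alkyne with the vinyl iodide proceeds with retention of the E geometry and tolerates free hydroxyls, the phenol and the β-keto ester.

Step 23
Reactants: 39 enyne anilide
Product: 40 (16E,18Z)-dienamide phenol
Conditions: H2 (1 atm), Pd/CaCO3 poisoned with Pb(OAc)2, quinoline, EtOAc, 23 °C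
Reagents that add atoms: none
Why: Lindlar semihydrogenation adds hydrogen syn to the alkyne only, giving the C18=C19 Z alkene; the trisubstituted alkenes are not reduced.

Step 24
Reactants: 40 (16E,18Z)-dienamide phenol
Product: 41 seco 2-acylamino-3-methyl-1,4-benzoquinone
Conditions: (KSO3)2NO (2.5 equiv), KH2PO4, acetone/H2O, 0 → 23 °C
Reagents that add atoms: potassium nitrosodisulfonate, [K+].[K+].[O]N(S(=O)(=O)[O-])S(=O)(=O)[O-]
Why: Teuber oxidation of a para-unsubstituted phenol gives the para-quinone; the position para to OH is the one next to the amide nitrogen, which yields exactly the 2-amido-3-methylquinone.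

Step 25
Reactants: 41 seco 2-acylamino-3-methyl-1,4-benzoquinone
Product: 44 macrocyclic naphthoquinone C11 carbinol (21-OTBS; 27,28-acetonide; 6,8-diol; 23,25-diol; C11 epimers), via persilylated bis-silyloxydiene 42 (not isolated), via persilylated naphthalene cycloadduct 43 (not isolated)
Conditions: TMSOTf (12 equiv), Et3N (16 equiv), CH2Cl2, 0 °C, 41 added over 10 h (final 0.5 mM), then 23 °C; then K2CO3, MeOH, air, 0 °C
Reagents that add atoms: none
Why: Proposed new method: soft enolisation silylates the hydroxyls and turns the β-keto ester into a 1-methoxy-1,3-bis(silyloxy)diene; its nucleophilic C5 terminus attacks the quinone carbon β to the more electrophilic, N–H-bonded C1 carbonyl (the amide nitrogen deactivates C4=O), so a regiocontrolled intramolecular Diels–Alder reaction under high dilution closes the benzenoid ring and the 23-membered ansa ring together, after which loss of MeOSiMe3, enolisation and air oxidation give the naphthoquinone; the closest known reactions are Brassard-type quinone/ketene-acetal diene annulations and macrocyclising intramolecular Diels–Alder reactions.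

Step 26
Reactants: 44 macrocyclic naphthoquinone C11 carbinol
Product: 45 21-O-TBS-27,28-O-isopropylidene derivative of the target (C11 ketone)
Conditions: activated MnO2 (30 equiv), CH2Cl2, 23 °C
Reagents that add atoms: none
Why: MnO2 oxidises only the doubly activated (benzylic and allylic) C11 carbinol, merging both epimers into the aryl enone while the C23 and C25 alcohols stay intact.

Step 27
Reactants: 45 21-O-TBS-27,28-O-isopropylidene derivative of the target
Product: 46 CNP0244244.1 (target)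
Conditions: 48% aq. HF, MeCN, 0 → 23 °C (short reaction time)
Reagents that add atoms: none
Why: Acidic fluoride cleaves the secondary TBS ether and hydrolyses the acetonide in one operation; with C11 already a ketone there is no ionisable benzylic carbinol, and no stereocentre is touched.

## Compound list

1 | methyl (S)-3-hydroxy-2-methylpropanoate | C[C@@H](CO)C(=O)OC | starting material
2 | methyl (S)-2-methyl-3-(triethylsilyloxy)propanoate | CC[Si](CC)(CC)OC[C@H](C)C(=O)OC | intermediate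
3 | (S)-2-methyl-3-(triethylsilyloxy)propanal | CC[Si](CC)(CC)OC[C@H](C)C=O | intermediate
4 | (S)-but-3-yn-2-ol | C[C@H](O)C#C | starting material
5 | (S)-but-3-yn-2-yl methanesulfonate | C[C@H](OS(C)(=O)=O)C#C | intermediate
6 | (2S,3R,4R)-2,4-dimethyl-1-(triethylsilyloxy)hex-5-yn-3-ol | CC[Si](CC)(CC)OC[C@H](C)[C@H](O)[C@H](C)C#C | intermediate
7 | (2S,3R,4R)-3-(tert-butyldimethylsilyloxy)-2,4-dimethyl-1-(triethylsilyloxy)hex-5-yne | CC[Si](CC)(CC)OC[C@H](C)[C@H](O[Si](C)(C)C(C)(C)C)[C@H](C)C#C | intermediate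
8 | (2R,3R,4R)-3-(tert-butyldimethylsilyloxy)-2,4-dimethylhex-5-ynal | O=C[C@H](C)[C@H](O[Si](C)(C)C(C)(C)C)[C@H](C)C#C | intermediate
9 | (R)-4-benzyl-3-propanoylthiazolidine-2-thione | CCC(=O)N1[C@H](Cc2ccccc2)CSC1=S | starting material
10 | methacrolein | CC(=C)C=O | starting material
11 | trichlorotitanium (Z)-enolate of 9 | C/C=C(\O[Ti](Cl)(Cl)Cl)N1[C@H](Cc2ccccc2)CSC1=S | intermediate
12 | (R)-4-benzyl-3-[(2R,3R)-3-hydroxy-2,4-dimethylpent-4-enoyl]thiazolidine-2-thione | C=C(C)[C@H](O)[C@@H](C)C(=O)N1[C@H](Cc2ccccc2)CSC1=S | intermediate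
13 | potassium methyl malonate | COC(=O)CC(=O)[O-].[K+] | starting material
14 | methyl (4R,5R)-5-hydroxy-4,6-dimethyl-3-oxohept-6-enoate | C=C(C)[C@H](O)[C@@H](C)C(=O)CC(=O)OC | intermediate
15 | methyl (3S,4S,5R)-3,5-dihydroxy-4,6-dimethylhept-6-enoate | C=C(C)[C@H](O)[C@@H](C)[C@@H](O)CC(=O)OC | intermediate
16 | methyl (3S,4S,5R)-3,5-dihydroxy-4-methyl-6-oxoheptanoate | CC(=O)[C@H](O)[C@@H](C)[C@@H](O)CC(=O)OC | intermediate
17 | prop-2-yn-1-ol | C#CCO | starting material
18 | (Z)-bromomagnesium 3-(bromomagnesio)-2-methylprop-2-en-1-olate | Br[Mg]/C=C(/C)CO[Mg]Br | intermediate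
19 | (Z)-3-iodo-2-methylprop-2-en-1-ol | I/C=C(/C)CO | intermediate
20 | (Z)-tert-butyl[(3-iodo-2-methylprop-2-en-1-yl)oxy]dimethylsilane | I/C=C(/C)CO[Si](C)(C)C(C)(C)C | intermediate
21 | (Z)-[3-(tert-butyldimethylsilyloxy)-2-methylprop-1-en-1-yl]lithium | [Li]/C=C(/C)CO[Si](C)(C)C(C)(C)C | intermediate
22 | (Z)-[3-(tert-butyldimethylsilyloxy)-2-methylprop-1-en-1-yl]magnesium bromide | Br[Mg]/C=C(/C)CO[Si](C)(C)C(C)(C)C | intermediate
23 | methyl (3S,4S,5R,6R,7Z)-9-(tert-butyldimethylsilyloxy)-3,5,6-trihydroxy-4,6,8-trimethylnon-7-enoate | CC(C)(C)[Si](C)(C)OC/C(C)=C\[C@@](C)(O)[C@H](O)[C@@H](C)[C@@H](O)CC(=O)OC | intermediate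
24 | methyl (3S,4S)-3-hydroxy-4-{(4R,5R)-5-[(Z)-3-(tert-butyldimethylsilyloxy)-2-methylprop-1-en-1-yl]-2,2,5-trimethyl-1,3-dioxolan-4-yl}pentanoate | CC(C)(C)[Si](C)(C)OC/C(C)=C\[C@@]1(C)OC(C)(C)O[C@@H]1[C@@H](C)[C@@H](O)CC(=O)OC | intermediate
25 | dilithium dianion of 24 (C25 alkoxide; Z ester enolate) | CC(C)(C)[Si](C)(C)OC/C(C)=C\[C@@]1(C)OC(C)(C)O[C@@H]1[C@@H](C)[C@@H](O[Li])/C=C(\O[Li])OC | intermediate
26 | open-chain C18–C11 aldol adduct (C24 methyl ester; 23,25-diol; 21-OTBS; 27,28-acetonide; C11H2OTBS; C18≡C19 alkyne; 12Z; C20–C28 arranged as in the target) | COC(=O)[C@H]([C@H](O)[C@H](C)[C@H](O[Si](C)(C)C(C)(C)C)[C@H](C)C#C)[C@H](O)[C@H](C)[C@H]1OC(C)(C)O[C@]1(C)/C=C(C)\CO[Si](C)(C)C(C)(C)C | intermediate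
27 | C11 allylic alcohol (as 26 but C11H2OH) | COC(=O)[C@H]([C@H](O)[C@H](C)[C@H](O[Si](C)(C)C(C)(C)C)[C@H](C)C#C)[C@H](O)[C@H](C)[C@H]1OC(C)(C)O[C@]1(C)/C=C(C)\CO | intermediate
28 | (Z)-enal (as 27 but C11HO) | COC(=O)[C@H]([C@H](O)[C@H](C)[C@H](O[Si](C)(C)C(C)(C)C)[C@H](C)C#C)[C@H](O)[C@H](C)[C@H]1OC(C)(C)O[C@]1(C)/C=C(C)\C=O | intermediate
29 | methyl 2-methyl-3-oxobutanoate | CC(=O)C(C)C(=O)OC | starting material
30 | sodium lithium dianion of 29 | COC(O[Na])=C(C)C(=C)O[Li] | intermediate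
31 | δ-hydroxy β-keto ester (28 extended by C5–C8; C11 and C7 epimers) | COC(=O)[C@H]([C@H](O)[C@H](C)[C@H](O[Si](C)(C)C(C)(C)C)[C@H](C)C#C)[C@H](O)[C@H](C)[C@H]1OC(C)(C)O[C@]1(C)/C=C(C)\C(O)CC(=O)C(C)C(=O)OC | intermediate
32 | diethyl 2-methylmalonate | CCOC(=O)C(C)C(=O)OCC | starting material
33 | iodoform | IC(I)I | starting material
34 | diethyl 2-(diiodomethyl)-2-methylmalonate | CCOC(=O)C(C)(C(I)I)C(=O)OCC | intermediate
35 | (E)-3-iodo-2-methylprop-2-enoic acid | C/C(=C\I)C(=O)O | intermediate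
36 | 3-amino-2-methylphenol | Cc1c(N)cccc1O | starting material
37 | (E)-3-iodo-2-methylprop-2-enoyl chloride | C/C(=C\I)C(=O)Cl | intermediate
38 | (E)-N-(3-hydroxy-2-methylphenyl)-3-iodo-2-methylprop-2-enamide | C/C(=C\I)C(=O)Nc1cccc(O)c1C | intermediate
39 | enyne anilide (16E; C18≡C19; phenol free) | COC(=O)[C@H]([C@H](O)[C@H](C)[C@H](O[Si](C)(C)C(C)(C)C)[C@H](C)C#C/C=C(\C)C(=O)Nc1cccc(O)c1C)[C@H](O)[C@H](C)[C@H]1OC(C)(C)O[C@]1(C)/C=C(C)\C(O)CC(=O)C(C)C(=O)OC | intermediate
40 | (16E,18Z)-dienamide phenol | COC(=O)[C@H]([C@H](O)[C@H](C)[C@H](O[Si](C)(C)C(C)(C)C)[C@H](C)/C=C\C=C(/C)C(=O)Nc1cccc(O)c1C)[C@H](O)[C@H](C)[C@H]1OC(C)(C)O[C@]1(C)/C=C(C)\C(O)CC(=O)C(C)C(=O)OC | intermediate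
41 | seco 2-acylamino-3-methyl-1,4-benzoquinone | COC(=O)[C@H]([C@H](O)[C@H](C)[C@H](O[Si](C)(C)C(C)(C)C)[C@H](C)/C=C\C=C(/C)C(=O)NC1=C(C)C(=O)C=CC1=O)[C@H](O)[C@H](C)[C@H]1OC(C)(C)O[C@]1(C)/C=C(C)\C(O)CC(=O)C(C)C(=O)OC | intermediate
42 | persilylated bis(silyloxy)diene of 41 (11-, 23-, 25-OTMS; C5=C6(OTMS)–C7(Me)=C8(OMe)OTMS) | COC(=O)[C@H]([C@H](O[Si](C)(C)C)[C@H](C)[C@H](O[Si](C)(C)C(C)(C)C)[C@H](C)/C=C\C=C(/C)C(=O)NC1=C(C)C(=O)C=CC1=O)[C@H](O[Si](C)(C)C)[C@H](C)[C@H]1OC(C)(C)O[C@]1(C)/C=C(C)\C(O[Si](C)(C)C)C=C(O[Si](C)(C)C)C(C)=C(OC)O[Si](C)(C)C | intermediate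
43 | persilylated macrocyclic naphthalene-1,4,6,8-tetrol (aromatised cycloadduct; all OH as OTMS except 21-OTBS and the acetonide) | COC(=O)[C@@H]1[C@H](O[Si](C)(C)C)[C@H](C)[C@H](O[Si](C)(C)C(C)(C)C)[C@H](C)/C=C\C=C(/C)C(=O)Nc2c(C)c(O[Si](C)(C)C)c3c(c(O[Si](C)(C)C)c(C)c(O[Si](C)(C)C)c3C(O[Si](C)(C)C)/C(C)=C\[C@@]4(C)OC(C)(C)O[C@@H]4[C@@H](C)[C@H]1O[Si](C)(C)C)c2O[Si](C)(C)C | intermediate
44 | macrocyclic naphthoquinone C11 carbinol (21-OTBS; 27,28-acetonide; C11 epimers) | COC(=O)[C@@H]1[C@H](O)[C@H](C)[C@H](O[Si](C)(C)C(C)(C)C)[C@H](C)/C=C\C=C(/C)C(=O)NC2=C(C)C(=O)c3c(c(O)c(C)c(O)c3C(O)/C(C)=C\[C@@]4(C)OC(C)(C)O[C@@H]4[C@@H](C)[C@H]1O)C2=O | intermediate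
45 | 21-O-TBS-27,28-O-isopropylidene derivative of the target | COC(=O)[C@@H]1[C@H](O)[C@H](C)[C@H](O[Si](C)(C)C(C)(C)C)[C@H](C)/C=C\C=C(/C)C(=O)NC2=C(C)C(=O)c3c(c(O)c(C)c(O)c3C(=O)/C(C)=C\[C@@]4(C)OC(C)(C)O[C@@H]4[C@@H](C)[C@H]1O)C2=O | intermediate
46 | CNP0244244.1 | COC(=O)[C@@H]1[C@H](O)[C@H](C)[C@H](O)[C@H](C)/C=C\C=C(/C)C(=O)NC2=C(C)C(=O)c3c(c(O)c(C)c(O)c3C(=O)/C(C)=C\[C@@](C)(O)[C@H](O)[C@@H](C)[C@H]1O)C2=O | target

## Step count and risks

Total: 27 steps. Longest linear sequence: 16 steps (7–10, 13–18, 22–27).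

**Step 25 (most likely to fail).** Risks are oligomerisation, amine or silyl triflate attack on the quinone, and weak regiocontrol from the amide alone. Fallback, setting out from 31 and 38 and coming back at 44: the two rings are made one after the other. Amide 38 is oxidised with (KSO3)2NO to the iodoacryloylaminoquinone F1. Alkyne 31 is converted with TMSOTf/Et3N into its persilylated bis(silyloxy)diene F2, which reacts with F1 in an intermolecular Diels–Alder/aromatisation (then K2CO3, MeOH, air) to give the open-chain naphthoquinone F3 carrying the terminal alkyne and the vinyl iodide. High-dilution intramolecular Sonogashira coupling (Pd(PPh3)4, CuI, Et3N) closes the ansa ring as the macrocyclic enyne F4. Semi-reduction with zinc activated by Cu(OAc)2 and AgNO3, followed by air re-oxidation of the hydroquinone, gives 44.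

**Step 15.** The C24 face is reliable, but the selectivity at the new carbinol C23 of a dianion aldol with a chiral aldehyde is uncertain. Fallback, setting out from 8 and 24 and coming back at 26: the bond is made by acylation and reduction instead. Aldehyde 8 is oxidised (NaClO2, NaH2PO4, 2-methylbut-2-ene) to the carboxylic acid F5 and activated with carbonyldiimidazole as the acyl imidazole F6. F6 acylates dianion 25 anti to the C25 alkoxide to give the C23 β-keto ester F7. Hydroxyl-directed reduction with Me4NBH(OAc)3 (internal delivery from the C25 hydroxyl, 1,3-anti) then sets C23 and gives 26.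

**Step 13.** The unprotected keto diol may lactonise, the ester may be attacked, and chelation control may be eroded by the second alkoxide. Fallback, setting out from 15 and coming back at 24: the diol is masked first. Diol 15 is converted (Me2C(OMe)2, PPTS) into the 1,3-dioxane F8 and ozonolysed to the methyl ketone F9. Alkenylmagnesium 22 is added under chelation by the ring oxygen to give the tertiary alcohol F10. Acid-catalysed acetonide migration (PPTS, acetone) from the twist-boat anti-1,3-dioxane to the 1,2-dioxolane gives 24.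

## Further compounds

F1 | step 25 | (E)-3-iodo-2-methyl-N-(2-methyl-3,6-dioxocyclohexa-1,4-dien-1-yl)prop-2-enamide | C/C(=C\I)C(=O)NC1=C(C)C(=O)C=CC1=O
F2 | step 25 | persilylated bis(silyloxy)diene of 31 | COC(=O)[C@H]([C@H](O[Si](C)(C)C)[C@H](C)[C@H](O[Si](C)(C)C(C)(C)C)[C@H](C)C#C)[C@H](O[Si](C)(C)C)[C@H](C)[C@H]1OC(C)(C)O[C@]1(C)/C=C(C)\C(O[Si](C)(C)C)C=C(O[Si](C)(C)C)C(C)=C(OC)O[Si](C)(C)C
F3 | step 25 | open-chain naphthoquinone with terminal alkyne and (E)-iodoacrylamide | COC(=O)[C@H]([C@H](O)[C@H](C)[C@H](O[Si](C)(C)C(C)(C)C)[C@H](C)C#C)[C@H](O)[C@H](C)[C@H]1OC(C)(C)O[C@]1(C)/C=C(C)\C(O)c1c(O)c(C)c(O)c2C(=O)C(NC(=O)/C(C)=C/I)=C(C)C(=O)c12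
F4 | step 25 | macrocyclic enyne naphthoquinone (C18≡C19) | COC(=O)[C@@H]1[C@H](O)[C@H](C)[C@H](O[Si](C)(C)C(C)(C)C)[C@H](C)C#C/C=C(\C)C(=O)NC2=C(C)C(=O)c3c(c(O)c(C)c(O)c3C(O)/C(C)=C\[C@@]4(C)OC(C)(C)O[C@@H]4[C@@H](C)[C@H]1O)C2=O
F5 | step 15 | (2R,3R,4R)-3-(tert-butyldimethylsilyloxy)-2,4-dimethylhex-5-ynoic acid | OC(=O)[C@H](C)[C@H](O[Si](C)(C)C(C)(C)C)[C@H](C)C#C
F6 | step 15 | 1-[(2R,3R,4R)-3-(tert-butyldimethylsilyloxy)-2,4-dimethylhex-5-ynoyl]imidazole | O=C([C@H](C)[C@H](O[Si](C)(C)C(C)(C)C)[C@H](C)C#C)n1ccnc1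
F7 | step 15 | C23 β-keto ester analogue of 26 | COC(=O)[C@H](C(=O)[C@H](C)[C@H](O[Si](C)(C)C(C)(C)C)[C@H](C)C#C)[C@H](O)[C@H](C)[C@H]1OC(C)(C)O[C@]1(C)/C=C(C)\CO[Si](C)(C)C(C)(C)C
F8 | step 13 | methyl 2-[(4S,5S,6R)-2,2,5-trimethyl-6-(prop-1-en-2-yl)-1,3-dioxan-4-yl]acetate | C=C(C)[C@@H]1OC(C)(C)O[C@@H](CC(=O)OC)[C@@H]1C
F9 | step 13 | methyl 2-[(4S,5S,6R)-6-acetyl-2,2,5-trimethyl-1,3-dioxan-4-yl]acetate | CC(=O)[C@@H]1OC(C)(C)O[C@@H](CC(=O)OC)[C@@H]1C
F10 | step 13 | dioxane-protected tertiary alcohol (C28 carbinol on the 25,27-acetonide) | CC(C)(C)[Si](C)(C)OC/C(C)=C\[C@@](C)(O)[C@@H]1OC(C)(C)O[C@@H](CC(=O)OC)[C@@H]1C
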